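**Plan**
- Retrosynthesis cuts, in order: the C6–O acyl bond of the side-chain ester; the exocyclic C11=C13 bond; the C4=C5 double bond of the nine-membered oxonine ring (furanone O, C3–C10), unfolded into C4(Cl)–SO2–C5 of a ten-membered 1-oxa-4-thiacyclodecane; the two C–S bonds; C5–C6 and C7–C8; the furanone O–C3 bond; C9–C10.
- Enabling feature: C4 sits on the furanone carbon C3 (vinylogous α-position of the C1 ketone) and C5 is a CH next to C6–O, so both alkene carbons can first be tied to one sulfur atom; loss of SO2 from that ring can only give the Z alkene inside the bridged oxonine.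
- Forward: furanone ring first (lactic acid, allyl bromide, but-1-yne), then the trans γ-lactone (aldol/lactonization), extension to C5, ten-membered sulfide ring by double S-alkylation, oxidation and chlorination, contraction to the oxonine, then methylenation and esterification.
- Stereochemistry: C10 from (S)-lactic acid (acetal-controlled allylation); C7/C8 from the (R)-benzyloxazolidinone syn-aldol; C6 from (S)-CBS reduction; side-chain carbinol from (R)-but-3-yn-2-ol; 4Z from the ring constraint in the contraction.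

Key step: step 17

Remark: germacrane numbering is used (C1 ketone, C2=C3 and O of the furanone, C4=C5 ring alkene with C15 methyl, C6 acyloxy carbon, C7/C8 lactone fusion, C9 methylene, C10 quaternary carbon with C14 methyl, C11–C13 methylene lactone); 22–26 are assumed to be carried as C4 epimer mixtures and 28–29 as C11 epimer mixtures, because both centres become sp2.

**Route**

Step 1
Reactants: 1 (S)-lactic acid; 2 pivalaldehyde
Product: 3 (2S,5S)-2-tert-butyl-5-methyl-1,3-dioxolan-4-one
Conditions: cat. p-TsOH, cat. H2SO4, pentane, reflux (Dean–Stark); crystallization at −78 °C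
Reagents that add atoms: none
Why: Acid-catalysed acetalization with water removal should give mainly the cis acetal, whose new acetal centre is set by the lactic acid centre under thermodynamic control and purified by crystallization.

Step 2
Reactants: 3 (2S,5S)-2-tert-butyl-5-methyl-1,3-dioxolan-4-one; 4 allyl bromide
Product: 5 (2S,5R)-2-tert-butyl-5-methyl-5-(prop-2-en-1-yl)-1,3-dioxolan-4-one
Conditions: LDA, THF, −78 °C; then 4, −78 → −20 °C
Reagents that add atoms: none
Why: Seebach alkylation (self-regeneration of stereocentres): the lithium enolate is allylated anti to the tert-butyl group, so allyl replaces H with retention and fixes the future C10 as R.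

Step 3
Reactants: 5 (2S,5R)-2-tert-butyl-5-methyl-5-(prop-2-en-1-yl)-1,3-dioxolan-4-one
Product: 6 (2R)-2-hydroxy-N-methoxy-N,2-dimethylpent-4-enamide
Conditions: MeNHOMe·HCl, i-PrMgCl, THF, −20 → 23 °C
Reagents that add atoms: N,O-dimethylhydroxylamine hydrochloride CNOC.Cl
Why: Weinreb aminolysis of the acylal lactone by the chloromagnesium amide opens the ring and releases pivalaldehyde without touching the quaternary centre.

Step 4
Reactants: 6 (2R)-2-hydroxy-N-methoxy-N,2-dimethylpent-4-enamide; 7 but-1-yne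
Product: 8 (4R)-4-hydroxy-4-methylnon-1-en-6-yn-5-one
Conditions: 7 (2.4 equiv), n-BuLi (2.3 equiv), THF, −78 °C; then 6, −78 → 0 °C; aq. NH4Cl
Reagents that add atoms: none
Why: Acylation of lithium butynide by the Weinreb amide (the alkoxide forms first, the chelated tetrahedral intermediate prevents over-addition) should give the γ-hydroxy ynone.

Step 5
Reactants: 8 (4R)-4-hydroxy-4-methylnon-1-en-6-yn-5-one
Product: 9 (2R)-5-ethyl-2-methyl-2-(prop-2-en-1-yl)furan-3(2H)-one
Conditions: AuCl3 (5 mol %), CH2Cl2, 23 °C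
Reagents that add atoms: none
Why: Gold-catalysed 5-endo-dig cycloisomerization (intramolecular oxa-Michael addition of the tertiary alcohol to the activated ynone) is the standard route from γ-hydroxy ynones to 3(2H)-furanones.

Step 6
Reactants: 9 (2R)-5-ethyl-2-methyl-2-(prop-2-en-1-yl)furan-3(2H)-one
Product: 10 [(2R)-5-ethyl-2-methyl-3-oxo-2,3-dihydrofuran-2-yl]acetaldehyde
Conditions: OsO4 (2 mol %), NaIO4, 2,6-lutidine, dioxane/H2O 3:1, 23 °C
Reagents that add atoms: osmium tetroxide (catalytic, transfers the oxygen) O=[Os](=O)(=O)=O; sodium periodate (terminal oxidant) [Na+].[O-]I(=O)(=O)=O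
Why: Lemieux–Johnson oxidation: the isolated terminal alkene is dihydroxylated far faster than the electron-poor push–pull furanone double bond, and periodate cleaves the diol to the C8 aldehyde.

Step 7
Reactants: 11 (4R)-4-benzyl-1,3-oxazolidin-2-one; 12 methyl 4-chloro-4-oxobutanoate
Product: 13 methyl 4-[(4R)-4-benzyl-2-oxo-1,3-oxazolidin-3-yl]-4-oxobutanoate
Conditions: n-BuLi, THF, −78 °C; then 12, −78 → 0 °C
Reagents that add atoms: none
Why: N-Acylation of the lithiated Evans oxazolidinone by the acid chloride, which reacts in preference to the methyl ester.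

Step 8
Reactants: 10 [(2R)-5-ethyl-2-methyl-3-oxo-2,3-dihydrofuran-2-yl]acetaldehyde; 13 methyl 4-[(4R)-4-benzyl-2-oxo-1,3-oxazolidin-3-yl]-4-oxobutanoate
Product: 15 trans-lactone imide (2S,3R), via aldol adduct 14 (not isolated)
Conditions: 13, Bu2BOTf, i-Pr2NEt, CH2Cl2, 0 °C; 10, −78 → 0 °C; pH 7 buffer, MeOH, H2O2; then CSA (cat.), CH2Cl2, 23 °C
Reagents that add atoms: none
Why: Evans syn-aldol reaction through the (Z)-boron enolate of the imide in a Zimmerman–Traxler chair, the (R)-benzyl auxiliary fixing C7 and C8 (3R,4S in 14), followed by acid-catalysed 5-exo-trig lactonization onto the methyl ester, which turns the syn aldol into the trans-disubstituted γ-lactone.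

Step 9
Reactants: 15 trans-lactone imide (2S,3R)
Product: 16 (2S,3R)-2-{[(2R)-5-ethyl-2-methyl-3-oxo-2,3-dihydrofuran-2-yl]methyl}-5-oxooxolane-3-carboxylic acid
Conditions: LiOH, H2O2, THF/H2O 3:1, 0 °C; Na2SO3; then HCl to pH 2
Reagents that add atoms: hydrogen peroxide (as LiOOH) OO
Why: Lithium hydroperoxide cleaves the exocyclic imide carbonyl selectively (standard auxiliary removal) without epimerizing C7, and any opened lactone recloses on acidification.

Step 10
Reactants: 16 (2S,3R)-2-{[(2R)-5-ethyl-2-methyl-3-oxo-2,3-dihydrofuran-2-yl]methyl}-5-oxooxolane-3-carboxylic acid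
Product: 19 bromomethyl ketone (4R,5S), via acid chloride 17 (not isolated), via diazoketone 18 (not isolated)
Conditions: (COCl)2, DMF (cat.), CH2Cl2, 0 → 23 °C; evaporate; CH2N2, Et2O/THF, 0 °C; then 48% aq. HBr, 0 °C
Reagents that add atoms: oxalyl chloride (Cl of 17 only) ClC(=O)C(=O)Cl; diazomethane C=[N+]=[N-]; hydrogen bromide Br
Why: Arndt–Eistert-type sequence stopped at the diazoketone: acid chloride formation, acylation of diazomethane and hydrobromination should give the bromomethyl ketone that brings in C5.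

Step 11
Reactants: 19 bromomethyl ketone (4R,5S)
Product: 20 (4S,5S)-4-[(1S)-2-bromo-1-hydroxyethyl]-5-{[(2R)-5-ethyl-2-methyl-3-oxo-2,3-dihydrofuran-2-yl]methyl}oxolan-2-one
Conditions: (S)-Me-CBS (20 mol %), BH3·SMe2, THF, −20 °C; MeOH quench
Reagents that add atoms: none
Why: Corey–Bakshi–Shibata reduction: the (S)-oxazaborolidine delivers hydride with bromomethyl as the small group and sets C6 as required, while the α-bromo ketone reacts far faster than the vinylogous ester carbonyl or the lactone.

Step 12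
Reactants: 20 bromohydrin (4S,5S,1'S)
Product: 21 (4R,5S)-4-[(1S)-2-bromo-1-{[tert-butyl(dimethyl)silyl]oxy}ethyl]-5-{[(2R)-5-ethyl-2-methyl-3-oxo-2,3-dihydrofuran-2-yl]methyl}oxolan-2-one
Conditions: TBSOTf, 2,6-lutidine, CH2Cl2, −78 → 0 °C
Reagents that add atoms: tert-butyldimethylsilyl triflate CC(C)(C)[Si](C)(C)OS(=O)(=O)C(F)(F)F
Why: Silylation with the silyl triflate and a hindered pyridine base protects O6 without epoxide formation from the bromohydrin.

Step 13
Reactants: 21 silyl ether bromide
Product: 22 dibromide (C4 epimers)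
Conditions: NBS (1.05 equiv), AIBN (cat.), PhCF3, 80 °C, visible light
Reagents that add atoms: N-bromosuccinimide O=C1CCC(=O)N1Br
Why: Wohl–Ziegler radical bromination at the CH2 of the 5-ethyl group (C4), whose radical is allylic to the furanone double bond, as known for 5-ethyl-3(2H)-furanones; both C4 epimers should form and both are used.

Step 14
Reactants: 22 dibromide (C4 epimers)
Product: 23 ten-membered cyclic sulfide (6S,7R,8S,10R; C4 epimers)
Conditions: Na2S·9H2O (1.1 equiv), DMF/H2O 20:1, 50 °C, high dilution (2 mM, syringe pump)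
Reagents that add atoms: sodium sulfide [Na+].[Na+].[S-2]
Why: Double SN2 alkylation of sulfide: the activated secondary bromide at C4 reacts first and the thiolate then closes the ten-membered ring on the primary C5 bromide, the classical entry to cyclic sulfides for Ramberg–Bäcklund chemistry, helped by the long C–S bonds.

Step 15
Reactants: 23 ten-membered cyclic sulfide
Product: 24 cyclic sulfone (C4 epimers)
Conditions: mCPBA (2.3 equiv), NaHCO3, CH2Cl2, 0 → 23 °C
Reagents that add atoms: 3-chloroperbenzoic acid OOC(=O)c1cccc(Cl)c1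
Why: Peracid oxidation of the sulfide through the sulfoxide to the sulfone; the electron-poor furanone double bond should not be epoxidized.

Step 16
Reactants: 24 cyclic sulfone
Product: 25 α-chloro sulfone (Cl at C4; epimers)
Conditions: LiHMDS (1.1 equiv), THF, −78 °C; NCS, −78 → −20 °C
Reagents that add atoms: N-chlorosuccinimide O=C1CCC(=O)N1Cl
Why: Electrophilic chlorination of the most acidic carbanion: C4–H lies between the sulfonyl group and the furanone C3 (vinylogous β-keto sulfone), so one equivalent of base ionizes only this position and NCS chlorinates it at the exocyclic carbon, as in furanone γ-anion chemistry.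

Step 17
Reactants: 25 α-chloro sulfone
Product: 27 oxonine lactone (4Z), via episulfone 26 (not isolated)
Conditions: t-BuOK (3 equiv), THF, −78 → 0 °C
Reagents that add atoms: none
Why: Ramberg–Bäcklund ring contraction: tert-butoxide removes a proton from C5, the only sulfone α-carbon that still carries hydrogen, and the carbanion displaces chloride from C4 in a 1,3-elimination to the thiirane 1,1-dioxide 26, which loses SO2 in a stereospecific cheletropic step. The closest known reaction type is the Ramberg–Bäcklund contraction of cyclic α-halo sulfones to strained medium-ring cycloalkenes. The only ring closed is the three-membered episulfone (3-exo-tet); the nine-membered oxonine is not closed directly but arises from the ten-membered 1-oxa-4-thiacyclodecane ring by extrusion of the sulfur atom. No stereocentre is created; the Z geometry of C4=C5 is fixed by the ring, because only the cis-fused episulfone fits the bridged bicycle and an E alkene cannot span a nine-membered ring that also carries the planar furanone. The step needs 1,3-displacement to outrun β-elimination of the C6 silyloxy group and dehydrochlorination toward C15; this is secured by the intramolecular three-membered closure at a carbon activated by the furanone, while deprotonation of the lactone α-CH2 is reversible and unproductive.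

Step 18
Reactants: 27 oxonine lactone (4Z)
Product: 28 11-(dimethylaminomethyl) lactone (C11 epimers)
Conditions: LDA (1.3 equiv), THF, −78 °C; CH2=NMe2+ I−, −78 → 23 °C
Reagents that add atoms: dimethyl(methylidene)ammonium iodide C=[N+](C)C.[I-]
Why: The kinetic lithium enolate of the γ-lactone (the only readily enolizable position, since C10 is quaternary and C4 is now sp2) undergoes a Mannich reaction with Eschenmoser's salt.

Step 19
Reactants: 28 11-(dimethylaminomethyl) lactone
Product: 30 α-methylene lactone, via ammonium iodide 29 (not isolated)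
Conditions: MeI, MeOH, 23 °C; then aq. NaHCO3/CH2Cl2, 23 °C
Reagents that add atoms: iodomethane (atoms in 29 only) CI
Why: Exhaustive N-methylation and base-induced Hofmann-type (E1cB) loss of trimethylamine, the standard second stage of lactone α-methylenation.

Step 20
Reactants: 30 α-methylene lactone
Product: 31 C6 alcohol (6R,7S,8S,10R)
Conditions: HF·pyridine, pyridine, THF, 0 → 23 °C
Reagents that add atoms: none
Why: Buffered fluoride desilylation frees O6 under slightly acidic conditions that should leave the methylene lactone and the vinylogous ester intact and not move the lactone to O6.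

Step 21
Reactants: 32 (2R)-but-3-yn-2-ol
Product: 33 tert-butyl{[(2R)-but-3-yn-2-yl]oxy}dimethylsilane
Conditions: TBSCl, imidazole, CH2Cl2, 0 → 23 °C
Reagents that add atoms: tert-butyldimethylsilyl chloride CC(C)(C)[Si](C)(C)Cl
Why: Standard silylation of the secondary propargylic alcohol; the stereocentre is not involved.

Step 22
Reactants: 33 tert-butyl{[(2R)-but-3-yn-2-yl]oxy}dimethylsilane
Product: 34 methyl (3R)-3-{[tert-butyl(dimethyl)silyl]oxy}-2-methylidenebutanoate
Conditions: Pd(OAc)2 (1 mol %), 2-(diphenylphosphino)pyridine (4 mol %), MsOH (2 mol %), CO (10 bar), MeOH (5 equiv), CH2Cl2, 45 °C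
Reagents that add atoms: carbon monoxide [C-]#[O+]; methanol CO
Why: Palladium/2-pyridylphosphine-catalysed Markovnikov methoxycarbonylation of a terminal alkyne should give the branched 2-substituted acrylate without touching the carbinol centre.

Step 23
Reactants: 34 methyl (3R)-3-{[tert-butyl(dimethyl)silyl]oxy}-2-methylidenebutanoate
Product: 35 (3R)-3-{[tert-butyl(dimethyl)silyl]oxy}-2-methylidenebutanoic acid
Conditions: LiOH·H2O, THF/MeOH/H2O, 23 °C; then 1 M HCl to pH 3
Reagents that add atoms: lithium hydroxide [Li+].[OH-]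
Why: Saponification of the methyl ester; the silyl ether and the stereocentre are stable to aqueous LiOH.

Step 24
Reactants: 31 C6 alcohol; 35 (3R)-3-{[tert-butyl(dimethyl)silyl]oxy}-2-methylidenebutanoic acid
Product: 37 silyl-protected target, via mixed anhydride 36 (not isolated)
Conditions: 35, 2,4,6-trichlorobenzoyl chloride, Et3N, THF, 23 °C; then 31, DMAP, toluene, 23 °C
Reagents that add atoms: 2,4,6-trichlorobenzoyl chloride (atoms in 36 only) O=C(Cl)c1c(Cl)cc(Cl)cc1Cl
Why: Yamaguchi esterification: DMAP attacks the acrylic carbonyl of the mixed anhydride and the acylpyridinium acylates the hindered allylic C6 alcohol with retention, which should be faster than lactone migration.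

Step 25
Reactants: 37 silyl-protected target
Product: 38 target CNP0266753.1
Conditions: HF·pyridine, THF, 0 → 23 °C
Reagents that add atoms: none
Why: Fluoride desilylation frees the side-chain alcohol under conditions that should spare both esters and both Michael acceptors.

**Compound list**

1 | (S)-lactic acid | C[C@H](O)C(=O)O | starting material
2 | pivalaldehyde (2,2-dimethylpropanal) | CC(C)(C)C=O | starting material
3 | (2S,5S)-2-tert-butyl-5-methyl-1,3-dioxolan-4-one (cis) | C[C@@H]1O[C@H](C(C)(C)C)OC1=O | intermediate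
4 | allyl bromide | C=CCBr | starting material
5 | (2S,5R)-2-tert-butyl-5-methyl-5-(prop-2-en-1-yl)-1,3-dioxolan-4-one | C=CC[C@@]1(C)O[C@H](C(C)(C)C)OC1=O | intermediate
6 | (2R)-2-hydroxy-N-methoxy-N,2-dimethylpent-4-enamide | C=CC[C@@](C)(O)C(=O)N(C)OC | intermediate
7 | but-1-yne | CCC#C | starting material
8 | (4R)-4-hydroxy-4-methylnon-1-en-6-yn-5-one | C=CC[C@@](C)(O)C(=O)C#CCC | intermediate
9 | (2R)-5-ethyl-2-methyl-2-(prop-2-en-1-yl)furan-3(2H)-one | C=CC[C@@]1(C)OC(CC)=CC1=O | intermediate
10 | [(2R)-5-ethyl-2-methyl-3-oxo-2,3-dihydrofuran-2-yl]acetaldehyde | O=CC[C@@]1(C)OC(CC)=CC1=O | intermediate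
11 | (4R)-4-benzyl-1,3-oxazolidin-2-one | O=C1N[C@H](Cc2ccccc2)CO1 | starting material
12 | methyl 4-chloro-4-oxobutanoate | COC(=O)CCC(Cl)=O | starting material
13 | methyl 4-[(4R)-4-benzyl-2-oxo-1,3-oxazolidin-3-yl]-4-oxobutanoate | COC(=O)CCC(=O)N1[C@H](Cc2ccccc2)COC1=O | intermediate
14 | methyl (3R,4S)-3-{[(4R)-4-benzyl-2-oxo-1,3-oxazolidin-3-yl]carbonyl}-5-[(2R)-5-ethyl-2-methyl-3-oxo-2,3-dihydrofuran-2-yl]-4-hydroxypentanoate (syn-aldol adduct) | COC(=O)C[C@@H](C(=O)N1[C@H](Cc2ccccc2)COC1=O)[C@@H](O)C[C@@]1(C)OC(CC)=CC1=O | intermediate (not isolated)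
15 | (4R)-4-benzyl-3-{[(2S,3R)-2-{[(2R)-5-ethyl-2-methyl-3-oxo-2,3-dihydrofuran-2-yl]methyl}-5-oxooxolan-3-yl]carbonyl}-1,3-oxazolidin-2-one (trans lactone) | O=C1C[C@@H](C(=O)N2[C@H](Cc3ccccc3)COC2=O)[C@H](C[C@@]2(C)OC(CC)=CC2=O)O1 | intermediate
16 | (2S,3R)-2-{[(2R)-5-ethyl-2-methyl-3-oxo-2,3-dihydrofuran-2-yl]methyl}-5-oxooxolane-3-carboxylic acid | O=C1C[C@@H](C(=O)O)[C@H](C[C@@]2(C)OC(CC)=CC2=O)O1 | intermediate
17 | (2S,3R)-2-{[(2R)-5-ethyl-2-methyl-3-oxo-2,3-dihydrofuran-2-yl]methyl}-5-oxooxolane-3-carbonyl chloride | O=C1C[C@@H](C(Cl)=O)[C@H](C[C@@]2(C)OC(CC)=CC2=O)O1 | intermediate (not isolated)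
18 | (4R,5S)-4-(2-diazoacetyl)-5-{[(2R)-5-ethyl-2-methyl-3-oxo-2,3-dihydrofuran-2-yl]methyl}oxolan-2-one | O=C1C[C@@H](C(=O)C=[N+]=[N-])[C@H](C[C@@]2(C)OC(CC)=CC2=O)O1 | intermediate (not isolated)
19 | (4R,5S)-4-(2-bromoacetyl)-5-{[(2R)-5-ethyl-2-methyl-3-oxo-2,3-dihydrofuran-2-yl]methyl}oxolan-2-one | O=C1C[C@@H](C(=O)CBr)[C@H](C[C@@]2(C)OC(CC)=CC2=O)O1 | intermediate
20 | (4S,5S)-4-[(1S)-2-bromo-1-hydroxyethyl]-5-{[(2R)-5-ethyl-2-methyl-3-oxo-2,3-dihydrofuran-2-yl]methyl}oxolan-2-one | O=C1C[C@@H]([C@H](O)CBr)[C@H](C[C@@]2(C)OC(CC)=CC2=O)O1 | intermediate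
21 | (4R,5S)-4-[(1S)-2-bromo-1-{[tert-butyl(dimethyl)silyl]oxy}ethyl]-5-{[(2R)-5-ethyl-2-methyl-3-oxo-2,3-dihydrofuran-2-yl]methyl}oxolan-2-one | O=C1C[C@@H]([C@H](O[Si](C)(C)C(C)(C)C)CBr)[C@H](C[C@@]2(C)OC(CC)=CC2=O)O1 | intermediate
22 | (4R,5S)-4-[(1S)-2-bromo-1-{[tert-butyl(dimethyl)silyl]oxy}ethyl]-5-{[(2R)-5-(1-bromoethyl)-2-methyl-3-oxo-2,3-dihydrofuran-2-yl]methyl}oxolan-2-one, both epimers at CHBr (C4) | O=C1C[C@@H]([C@H](O[Si](C)(C)C(C)(C)C)CBr)[C@H](C[C@@]2(C)OC(C(C)Br)=CC2=O)O1 | intermediate
23 | ten-membered cyclic sulfide: S joins C4 (CH–CH3 on the furanone) and C5 (CH2 next to C6–OTBS), trans γ-lactone at C7/C8, (6S,7R,8S,10R), C4 epimers | O=C1C[C@H]2[C@H](O[Si](C)(C)C(C)(C)C)CSC(C)C3=CC(=O)[C@](C)(O3)C[C@@H]2O1 | intermediate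
24 | S,S-dioxide (sulfone) of 23, C4 epimers | O=C1C[C@H]2[C@H](O[Si](C)(C)C(C)(C)C)CS(=O)(=O)C(C)C3=CC(=O)[C@](C)(O3)C[C@@H]2O1 | intermediate
25 | 4-chloro sulfone (Cl on C4 of 24), C4 epimers | O=C1C[C@H]2[C@H](O[Si](C)(C)C(C)(C)C)CS(=O)(=O)C(C)(Cl)C3=CC(=O)[C@](C)(O3)C[C@@H]2O1 | intermediate
26 | episulfone: thiirane 1,1-dioxide across C4–C5 fused to the nine-membered ring | O=C1C[C@H]2[C@H](O[Si](C)(C)C(C)(C)C)C4S(=O)(=O)C4(C)C3=CC(=O)[C@](C)(O3)C[C@@H]2O1 | intermediate (not isolated)
27 | (4Z,6R,7R,8S,10R)-6-O-TBS oxonine-furanone with saturated lactone α-CH2 (13-nor core) | O=C1C[C@H]2[C@H](O[Si](C)(C)C(C)(C)C)/C=C(C)\C3=CC(=O)[C@](C)(O3)C[C@@H]2O1 | intermediate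
28 | 11-(dimethylaminomethyl) derivative of 27, C11 epimers | O=C1C(CN(C)C)[C@H]2[C@H](O[Si](C)(C)C(C)(C)C)/C=C(C)\C3=CC(=O)[C@](C)(O3)C[C@@H]2O1 | intermediate
29 | 11-(trimethylammoniomethyl) iodide of 27 | O=C1C(C[N+](C)(C)C)[C@H]2[C@H](O[Si](C)(C)C(C)(C)C)/C=C(C)\C3=CC(=O)[C@](C)(O3)C[C@@H]2O1.[I-] | intermediate (not isolated)
30 | (4Z,6R,7R,8S,10R)-6-O-TBS α-methylene lactone | O=C1C(=C)[C@H]2[C@H](O[Si](C)(C)C(C)(C)C)/C=C(C)\C3=CC(=O)[C@](C)(O3)C[C@@H]2O1 | intermediate
31 | (4Z,6R,7S,8S,10R)-6-hydroxy α-methylene lactone (core alcohol) | O=C1C(=C)[C@H]2[C@H](O)/C=C(C)\C3=CC(=O)[C@](C)(O3)C[C@@H]2O1 | intermediate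
32 | (2R)-but-3-yn-2-ol | C#C[C@@H](C)O | starting material
33 | tert-butyl{[(2R)-but-3-yn-2-yl]oxy}dimethylsilane | C#C[C@@H](C)O[Si](C)(C)C(C)(C)C | intermediate
34 | methyl (3R)-3-{[tert-butyl(dimethyl)silyl]oxy}-2-methylidenebutanoate | C=C(C(=O)OC)[C@@H](C)O[Si](C)(C)C(C)(C)C | intermediate
35 | (3R)-3-{[tert-butyl(dimethyl)silyl]oxy}-2-methylidenebutanoic acid | C=C(C(=O)O)[C@@H](C)O[Si](C)(C)C(C)(C)C | intermediate
36 | mixed anhydride of 35 with 2,4,6-trichlorobenzoic acid | C=C(C(=O)OC(=O)c1c(Cl)cc(Cl)cc1Cl)[C@@H](C)O[Si](C)(C)C(C)(C)C | intermediate (not isolated)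
37 | (3R)-3-(TBS-oxy)-2-methylidenebutanoate of 31 (silyl-protected target) | O=C1C(=C)[C@H]2[C@H](OC(=O)C(=C)[C@@H](C)O[Si](C)(C)C(C)(C)C)/C=C(C)\C3=CC(=O)[C@](C)(O3)C[C@@H]2O1 | intermediate
38 | CNP0266753.1: (4Z,6R,7R,8S,10R) core with trans 8,12-methylene lactone and (3R)-3-hydroxy-2-methylidenebutanoate at O6 | O=C1C(=C)[C@H]2[C@H](OC(=O)C(=C)[C@@H](C)O)/C=C(C)\C3=CC(=O)[C@](C)(O3)C[C@@H]2O1 | target

**Summary**

Total step count: 25. Longest linear sequence: 21 steps (1–6, 8–20, 24, 25).

Steps most likely to fail: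

1. Step 17. The C5 carbanion may expel the C6 silyloxy group by β-elimination, or the chloride may be lost by dehydrochlorination toward C15, before the strained episulfone closes. The fallback sets out from 22 and comes back at 27. Arbuzov reaction with triethyl phosphite (1 equiv, 80 °C) at the activated secondary bromide should give the diethyl phosphonate F1. Kornblum-type oxidation of the remaining primary bromide (AgBF4, DMSO, then Et3N) should give the α-silyloxy aldehyde F2. Intramolecular Horner–Wadsworth–Emmons olefination (LiCl, DBU, MeCN, high dilution) would then form C4=C5 directly, with the ring again enforcing Z, and deliver 27.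

2. Step 14. Intermolecular oligomerization, or E2 loss of HBr at C4, may compete with closure of the ten-membered ring. The fallback sets out from 22 and comes back at 23. Potassium thioacetate (1 equiv, DMF, −20 °C) should displace only the activated C4 bromide to give the thioacetate F3. Methanolysis with K2CO3 in degassed MeOH/THF at high dilution frees the thiolate, which closes in a unimolecular step onto the C5 bromide to give 23.

3. Step 13. Polar bromination at the furanone ring carbon C2, or over-bromination, may compete with radical substitution at C4. The fallback sets out from 21 and comes back at 22. Soft enolization with TMSOTf/Et3N (CH2Cl2, −78 → 0 °C) should give the cross-conjugated silyl dienol ether F4, because C4–H is the only enolizable position of the furanone. NBS in THF at −78 °C should then brominate the γ-carbon in a polar reaction that restores the furanone and gives 22.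

Further compounds
F1 | step 17 | diethyl {1-[(2R)-2-{[(2S,3R)-3-[(1S)-2-bromo-1-{[tert-butyl(dimethyl)silyl]oxy}ethyl]-5-oxooxolan-2-yl]methyl}-2-methyl-3-oxo-2,3-dihydrofuran-5-yl]ethyl}phosphonate (C4 epimers) | O=C1C[C@@H]([C@H](O[Si](C)(C)C(C)(C)C)CBr)[C@H](C[C@@]2(C)OC(C(C)P(=O)(OCC)OCC)=CC2=O)O1
F2 | step 17 | phosphonate aldehyde: F1 with the CH2Br group replaced by CHO (C5 aldehyde, C6–OTBS) | O=C1C[C@@H]([C@H](O[Si](C)(C)C(C)(C)C)C=O)[C@H](C[C@@]2(C)OC(C(C)P(=O)(OCC)OCC)=CC2=O)O1
F3 | step 14 | S-{1-[(2R)-2-{[(2S,3R)-3-[(1S)-2-bromo-1-{[tert-butyl(dimethyl)silyl]oxy}ethyl]-5-oxooxolan-2-yl]methyl}-2-methyl-3-oxo-2,3-dihydrofuran-5-yl]ethyl} ethanethioate (C4 epimers) | O=C1C[C@@H]([C@H](O[Si](C)(C)C(C)(C)C)CBr)[C@H](C[C@@]2(C)OC(C(C)SC(C)=O)=CC2=O)O1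
F4 | step 13 | silyl dienol ether of 21: 5-ethylidene-2-methyl-3-(trimethylsilyloxy)-2,5-dihydrofuran-2-yl unit in place of the furanone | O=C1C[C@@H]([C@H](O[Si](C)(C)C(C)(C)C)CBr)[C@H](C[C@@]2(C)OC(=CC)C=C2O[Si](C)(C)C)O1
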